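The earlier runs and the new flask stem from a simulated flask with made-up constants, noise included.

At 8.00 d the north-west run holds 65.8% of its L charge as G. I call this fraction of the L charge standing as G at a given time the capture share, or yield on L, and I carry it to the new flask.

| flask | Z | L | X | remark | time |
|---|---|---|---|---|---|
| north | 0.077 M (fed, over 2.5 h) | 0.046 M | 0.0616 M | run made earlier |  |
| north-west | 0.077 M (fed, over 2.5 h) | 0.069 M | 0.0616 M | run made earlier |  |
| flask | 0.077 M (fed, over 2.5 h) | 0.0924 M | 0.0616 M |  | 8.0 d |

| run | time / d | Z / % | G / % |
|---|---|---|---|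
| north | 2.50 | 64 | 38 |
| north | 5.00 | 61 | 38 |
| north | 8.00 | 60 | 42 |
| north | 10.0 | 56 | 40 |
| north-west | 2.50 | 49 | 52 |
| north-west | 5.00 | 43 | 57 |
| north-west | 8.00 | 43 | 59 |
| north-west | 10.0 | 36 | 57 |

(scatter of a reading: 2 percentage points)

- the earlier runs were read with a standard deviation of 2 percentage points
- the earlier runs do not show how much of L is bound; that part of a forecast is a guess

- part of the Z that has reacted at 8.0 d
- share of free L in free L and J together, at 8.0 d

Z is fed into L and X, and I read the north-west run by its rate of G, as a fraction of the Z charge. The mean rate is 0.208 d⁻¹ up to 2.50 d and 0.0127 d⁻¹ from there to 8.00 d, a slowing by a factor of 16.3. That late rate rests on a small difference of readings, so the factor is rough.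

I take the rate to go with Z and with L. The fall of Z to 43% then gives a factor of 2.33, and the L turned into G gives 2.93. A factor of 2.40 remains, so I conclude that L also leaves by a way that makes no G.

The north-west run still drifts at 0.0127 d⁻¹, so I use the capture share as a value at 8.00 d, not as an end value. It is 70.3% in the north run, and the L charges rise in nearly even steps. Continuing that step gives me 61.4% and 73.7% of Z reacted, though with 2 percentage points on each reading the step itself is barely read. I reckon no free share of L, as the runs do not show bound L.

The forecast says 72%, a little below mine, and 40%, holding that “roughly two-thirds of L ends up as G”.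

The flask gives 73.1% of Z reacted and 79.1% for the free share.

    Z + L ⇌ Q + G (K = 1.10, k = 1.50 M⁻¹ h⁻¹)
    L + Q ⇌ J, settled at all times (K = 14000 M⁻¹)
    Q + X ⇌ E, settled at all times (K = 5.30 × 10⁵ M⁻¹)
    L ⇌ D (K = 20.0, k = 0.0540 h⁻¹)

Its capture share is 60.9%, below the north-west 65.8%. With L ⇌ D struck out, the flask reaches 96.3%. In a neighbour flask, with the same L and 0.19 M of Z, 36.3% of the Z has reacted at the same time, and the capture share is 74.5%.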